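**Plan**

- Cuts, in retrosynthetic order: the eleven O–alkyl bonds of a fully etherified pentamer; the diaryl ether between position 4 of ring C and the position-1 oxygen of ring D, giving an ABC bromide and a DE phenol; the ether between ring A and the position-1 oxygen of ring B, giving a ring A boronic acid; then rings B and D themselves, each opened between positions 3 and 4 to a four-membered ring whose aryloxy group is the ether on position 6.
- Enabling feature (rings A to E in SMILES order): ring D carries its oxygen to ring C on position 1, para to the hydroxyl on position 4 and flanked by the hydroxyl on position 2 and the ether oxygen to ring E on position 6, and ring B repeats this pattern. A 3-aryloxy-4-silyloxy-4-(1-ethoxyvinyl)cyclobut-2-enone holds these six carbons in order: quaternary carbon (position 1), vinyl α-carbon (2), vinyl CH2 (3), carbonyl carbon (4), ring CH (5), aryloxy-bearing carbon (6).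
- Forward: diisopropyl squarate is taken to semisquaric chloride, which esterifies the ring E phenol and the ring C phenol. One batch of 1-ethoxyvinyllithium is added to both esters, and thermal ring expansion then builds ring D (on E) and ring B (on C).
- Ring A is added by Chan–Lam coupling, the ABC bromide and the DE phenol are joined by Ullmann etherification, and BBr3 frees the eleven phenols.
- Stereochemistry: the target is achiral; the only stereocentre on the way (the cyclobutenone carbinol carbon) is racemic and becomes aromatic.

Key step: step 7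

Remark: ring positions are counted from the carbon bearing the ether oxygen to the preceding ring (position 1). 2,4,6-Trimethoxyphenol and 4-bromo-2,6-dimethoxyphenol are taken as purchased. Esters 7 and 18 are both in hand before the organolithium of step 5 is made, so that one batch serves steps 6 and 11 on the same day.

**Route**

Step 1
Reactants: 1 diisopropyl squarate
Product: 3 isopropyl semisquarate (3-isopropoxycyclobut-3-ene-1,2-dione), via hydroxycyclobutenone 2 (not isolated)
Conditions: LiAlH(OtBu)3, THF, −78 → 0 °C; then 12 M HCl (cat.), CH2Cl2, rt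
Reagents that add atoms: none
Why: The bulky hydride LiAlH(OtBu)3 should stop at a single 1,2-reduction of one squarate carbonyl, and acid then ionises the carbinol and expels isopropanol from the alkoxy-stabilised cyclobutenyl cation (the usual squarate adduct-to-dione hydrolysis) to leave the C–H semisquarate.

Step 2
Reactants: 3 isopropyl semisquarate
Product: 4 semisquaric acid (3-hydroxycyclobut-3-ene-1,2-dione)
Conditions: 2 M HCl, THF/H2O, 50 °C; evaporate
Reagents that add atoms: water, O
Why: Acid-catalysed vinylogous ester hydrolysis (addition of water at the alkoxy-bearing carbon, loss of isopropanol) should give the strongly acidic vinylogous carboxylic acid, which is isolated by evaporation.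

Step 3
Reactants: 4 semisquaric acid
Product: 5 semisquaric chloride (3-chlorocyclobut-3-ene-1,2-dione)
Conditions: (COCl)2, DMF (cat.), CH2Cl2, 0 °C → rt
Reagents that add atoms: oxalyl chloride, O=C(Cl)C(Cl)=O
Why: Vilsmeier-type chlorination with oxalyl chloride and catalytic DMF converts the vinylogous carboxylic acid into its acid chloride as it would a carboxylic acid, the by-products being gases.

Step 4
Reactants: 5 semisquaric chloride; 6 2,4,6-trimethoxyphenol
Product: 7 3-(2,4,6-trimethoxyphenoxy)cyclobut-3-ene-1,2-dione
Conditions: i-Pr2NEt, CH2Cl2, −78 → 0 °C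
Reagents that add atoms: none
Why: Vinylogous acyl substitution (addition–elimination of the phenoxide at the chlorine-bearing carbon, a Schotten–Baumann-type esterification) is insensitive to the two ortho methoxy groups, and with base at low temperature the phenol oxygen should react ahead of the electron-rich ring carbons.

Step 5
Reactants: 8 ethyl vinyl ether
Product: 9 1-ethoxyvinyllithium (THF solution, used the same day)
Conditions: t-BuLi (pentane), 8 in slight excess, THF, −78 → 0 °C, then −78 °C
Reagents that add atoms: tert-butyllithium, [Li]C(C)(C)C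
Why: Deprotonation of the α-vinylic C–H of the enol ether by t-BuLi is the standard entry to this acyl anion equivalent, and one titrated batch free of residual alkyllithium, divided between steps 6 and 11, keeps t-BuLi away from the electrophilic diones and from the aryl bromide of 18.

Step 6
Reactants: 7 3-(2,4,6-trimethoxyphenoxy)cyclobut-3-ene-1,2-dione; 9 1-ethoxyvinyllithium
Product: 11 4-(tert-butyldimethylsilyloxy)-4-(1-ethoxyvinyl)-3-(2,4,6-trimethoxyphenoxy)cyclobut-2-en-1-one (racemic), via lithium alkoxide 10 (not isolated)
Conditions: 9 added to 7, THF, −78 °C; then TBSOTf, −78 → 0 °C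
Reagents that add atoms: tert-butyldimethylsilyl trifluoromethanesulfonate (TBSOTf), CC(C)(C)[Si](C)(C)OS(=O)(=O)C(F)(F)F
Why: 1,2-Addition of the α-lithiated enol ether should occur at the ketone carbonyl beside the aryloxy-bearing carbon, because the other carbonyl is deactivated as a vinylogous ester and the doubly ortho-substituted aryloxy group shields its carbon from conjugate addition–elimination, and the tertiary lithium alkoxide is then silylated in the flask by the silyl triflate; the new carbinol centre is racemic and is lost in step 7.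

Step 7
Reactants: 11 4-(tert-butyldimethylsilyloxy)-4-(1-ethoxyvinyl)-3-(2,4,6-trimethoxyphenoxy)cyclobut-2-en-1-one
Product: 14 DE phenol 4-(tert-butyldimethylsilyloxy)-3-ethoxy-5-(2,4,6-trimethoxyphenoxy)phenol, via dienylketene 12 (not isolated), via cyclohexadienone 13 (not isolated)
Conditions: toluene (degassed), 110 °C
Reagents that add atoms: none
Why: Heating should trigger conrotatory 4π-electrocyclic opening of the cyclobutenone by cleavage of the bond between the carbonyl carbon and the quaternary carbon, giving dienylketene 12. The silyloxy donor on the breaking sp3 carbon rotates outward (torquoselectivity of oxygen donors), so the 1-ethoxyvinyl group turns inward and lies cis to the ketene; this is the one selectivity the step needs, and the oxygen substituent on the quaternary carbon secures it. Thermal disrotatory 6π-electrocyclisation then joins the vinyl CH2 (future position 3 of ring D) to the ketene carbon (future position 4) and closes ring D as cyclohexa-2,4-dienone 13, which enolises to the phenol. The closest known reaction is the Moore rearrangement of squarate-derived 4-alkenyl-4-(silyloxy)cyclobutenones to mono-silylated hydroquinones. No stereocentre is created: the racemic carbinol carbon becomes aromatic position 1, and the constitution of 11 fixes the arene with the position-1 oxygen silylated, ethoxy on position 2, a free hydroxyl on position 4 and ring E on the position-6 oxygen.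

Step 8
Reactants: 14 DE phenol
Product: 15 tert-butyl[2-ethoxy-4-methoxy-6-(2,4,6-trimethoxyphenoxy)phenoxy]dimethylsilane
Conditions: MeI, K2CO3, acetone, 40 °C
Reagents that add atoms: iodomethane, CI
Why: Williamson O-methylation of the only free phenol, which sits between two ring hydrogens, while the silyl ether between two ortho substituents should be inert to K2CO3 in dry acetone.

Step 9
Reactants: 15 tert-butyl[2-ethoxy-4-methoxy-6-(2,4,6-trimethoxyphenoxy)phenoxy]dimethylsilane
Product: 16 2-ethoxy-4-methoxy-6-(2,4,6-trimethoxyphenoxy)phenol (DE phenol with the position-1 hydroxyl of ring D free)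
Conditions: Bu4NF, AcOH, THF, 0 °C, Ar
Reagents that add atoms: none
Why: Fluoride-induced desilylation of the aryl silyl ether is driven by Si–F bond formation, and AcOH buffering releases the electron-rich phenol in neutral form and not as its oxidation-prone phenoxide.

Step 10
Reactants: 5 semisquaric chloride; 17 4-bromo-2,6-dimethoxyphenol
Product: 18 3-(4-bromo-2,6-dimethoxyphenoxy)cyclobut-3-ene-1,2-dione
Conditions: i-Pr2NEt, CH2Cl2, −78 → 0 °C
Reagents that add atoms: none
Why: The same vinylogous acyl substitution as in step 4, with the aryl bromide as a spectator.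

Step 11
Reactants: 9 1-ethoxyvinyllithium; 18 3-(4-bromo-2,6-dimethoxyphenoxy)cyclobut-3-ene-1,2-dione
Product: 20 3-(4-bromo-2,6-dimethoxyphenoxy)-4-(tert-butyldimethylsilyloxy)-4-(1-ethoxyvinyl)cyclobut-2-en-1-one (racemic), via lithium alkoxide 19 (not isolated)
Conditions: 9 added to 18, THF, −78 °C; then TBSOTf, −78 → 0 °C
Reagents that add atoms: tert-butyldimethylsilyl trifluoromethanesulfonate (TBSOTf), CC(C)(C)[Si](C)(C)OS(=O)(=O)C(F)(F)F
Why: The same regioselective 1,2-addition and in-flask O-silylation as in step 6, in which the sp2 organolithium, already free of t-BuLi, should be consumed by the very electrophilic ketone carbonyl at −78 °C before bromine–lithium exchange with the aryl bromide can compete.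

Step 12
Reactants: 20 3-(4-bromo-2,6-dimethoxyphenoxy)-4-(tert-butyldimethylsilyloxy)-4-(1-ethoxyvinyl)cyclobut-2-en-1-one
Product: 23 BC phenol 3-(4-bromo-2,6-dimethoxyphenoxy)-4-(tert-butyldimethylsilyloxy)-5-ethoxyphenol, via dienylketene 21 (not isolated), via cyclohexadienone 22 (not isolated)
Conditions: toluene (degassed), 110 °C
Reagents that add atoms: none
Why: Moore rearrangement as in step 7 (4π opening with outward rotation of the silyloxy group, 6π-electrocyclisation of dienylketene 21 joining positions 3 and 4 of ring B, enolisation of dienone 22) should give ring B with ring C on its position-6 oxygen, the position-1 oxygen silylated and the position-4 hydroxyl free.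

Step 13
Reactants: 23 BC phenol
Product: 24 [2-(4-bromo-2,6-dimethoxyphenoxy)-6-ethoxy-4-methoxyphenoxy](tert-butyl)dimethylsilane
Conditions: MeI, K2CO3, acetone, 40 °C
Reagents that add atoms: iodomethane, CI
Why: Williamson O-methylation of the unhindered position-4 phenol of ring B, as in step 8.

Step 14
Reactants: 24 [2-(4-bromo-2,6-dimethoxyphenoxy)-6-ethoxy-4-methoxyphenoxy](tert-butyl)dimethylsilane
Product: 25 2-(4-bromo-2,6-dimethoxyphenoxy)-6-ethoxy-4-methoxyphenol (BC phenol with the position-1 hydroxyl of ring B free)
Conditions: Bu4NF, AcOH, THF, 0 °C, Ar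
Reagents that add atoms: none
Why: Buffered fluoride desilylation as in step 9 frees the position-1 phenol of ring B.

Step 15
Reactants: 25 2-(4-bromo-2,6-dimethoxyphenoxy)-6-ethoxy-4-methoxyphenol; 26 3,5-dimethoxyphenylboronic acid
Product: 27 ABC bromide 5-bromo-2-[2-(3,5-dimethoxyphenoxy)-3-ethoxy-5-methoxyphenoxy]-1,3-dimethoxybenzene
Conditions: Cu(OAc)2, pyridine, 4 Å MS, CH2Cl2, O2 (1 atm), rt
Reagents that add atoms: none
Why: Chan–Lam oxidative etherification, in which the phenoxide binds divalent copper, the unhindered arylboronic acid transmetalates and C–O reductive elimination occurs from trivalent copper at room temperature, is known to accept 2,6-disubstituted phenols and to leave aryl bromides untouched.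

Step 16
Reactants: 16 2-ethoxy-4-methoxy-6-(2,4,6-trimethoxyphenoxy)phenol; 27 ABC bromide
Product: 28 fully etherified pentamer (nine methyl ethers and two ethyl ethers)
Conditions: CuI (cat.), picolinic acid (cat.), K3PO4, DMSO, 100 °C, Ar
Reagents that add atoms: none
Why: Ullmann diaryl ether synthesis with the CuI/picolinic acid system is established for 2,6-disubstituted phenols and unactivated aryl bromides, and the bromine of ring C sits between two ring hydrogens, so only the phenol partner is hindered.

Step 17
Reactants: 28 fully etherified pentamer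
Product: 29 target CNP0018313.0 (undecahydroxy pentamer)
Conditions: BBr3 (large excess), CH2Cl2, −78 °C → rt; then H2O, Ar
Reagents that add atoms: none
Why: Lewis-acid ether cleavage: BBr3 complexes each alkyl aryl ether oxygen and bromide removes the methyl or ethyl group by SN2, while the four diaryl ethers, having no sp3 carbon on oxygen, should survive; hydrolysis of the aryl borates liberates the eleven phenols.

**Compound list**

1 | diisopropyl squarate | CC(C)OC1=C(OC(C)C)C(=O)C1=O | starting material
2 | 4-hydroxy-2,3-diisopropoxycyclobut-2-en-1-one (racemic; not isolated) | CC(C)OC1=C(OC(C)C)C(O)C1=O | intermediate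
3 | isopropyl semisquarate, 3-isopropoxycyclobut-3-ene-1,2-dione | CC(C)OC1=CC(=O)C1=O | intermediate
4 | semisquaric acid, 3-hydroxycyclobut-3-ene-1,2-dione | OC1=CC(=O)C1=O | intermediate
5 | semisquaric chloride, 3-chlorocyclobut-3-ene-1,2-dione | ClC1=CC(=O)C1=O | intermediate
6 | 2,4,6-trimethoxyphenol | COc1cc(OC)c(O)c(OC)c1 | starting material
7 | 3-(2,4,6-trimethoxyphenoxy)cyclobut-3-ene-1,2-dione | COc1cc(OC)c(OC2=CC(=O)C2=O)c(OC)c1 | intermediate
8 | ethyl vinyl ether | C=COCC | starting material
9 | 1-ethoxyvinyllithium (THF solution, used the same day) | [Li]C(=C)OCC | intermediate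
10 | lithium 1-(1-ethoxyvinyl)-4-oxo-2-(2,4,6-trimethoxyphenoxy)cyclobut-2-en-1-olate (racemic; not isolated) | [Li+].[O-]C1(C(=C)OCC)C(=O)C=C1Oc1c(OC)cc(OC)cc1OC | intermediate
11 | 4-(tert-butyldimethylsilyloxy)-4-(1-ethoxyvinyl)-3-(2,4,6-trimethoxyphenoxy)cyclobut-2-en-1-one (racemic) | CCOC(=C)C1(O[Si](C)(C)C(C)(C)C)C(=O)C=C1Oc1c(OC)cc(OC)cc1OC | intermediate
12 | (3Z)-4-(tert-butyldimethylsilyloxy)-5-ethoxy-3-(2,4,6-trimethoxyphenoxy)hexa-1,3,5-trien-1-one (dienylketene; not isolated) | O=C=C/C(Oc1c(OC)cc(OC)cc1OC)=C(\C(=C)OCC)O[Si](C)(C)C(C)(C)C | intermediate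
13 | 4-(tert-butyldimethylsilyloxy)-5-ethoxy-3-(2,4,6-trimethoxyphenoxy)cyclohexa-2,4-dien-1-one (not isolated) | O=C1C=C(Oc2c(OC)cc(OC)cc2OC)C(O[Si](C)(C)C(C)(C)C)=C(OCC)C1 | intermediate
14 | 4-(tert-butyldimethylsilyloxy)-3-ethoxy-5-(2,4,6-trimethoxyphenoxy)phenol | CCOc1cc(O)cc(Oc2c(OC)cc(OC)cc2OC)c1O[Si](C)(C)C(C)(C)C | intermediate
15 | tert-butyl[2-ethoxy-4-methoxy-6-(2,4,6-trimethoxyphenoxy)phenoxy]dimethylsilane | CCOc1cc(OC)cc(Oc2c(OC)cc(OC)cc2OC)c1O[Si](C)(C)C(C)(C)C | intermediate
16 | 2-ethoxy-4-methoxy-6-(2,4,6-trimethoxyphenoxy)phenol | CCOc1cc(OC)cc(Oc2c(OC)cc(OC)cc2OC)c1O | intermediate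
17 | 4-bromo-2,6-dimethoxyphenol | COc1cc(Br)cc(OC)c1O | starting material
18 | 3-(4-bromo-2,6-dimethoxyphenoxy)cyclobut-3-ene-1,2-dione | COc1cc(Br)cc(OC)c1OC1=CC(=O)C1=O | intermediate
19 | lithium 2-(4-bromo-2,6-dimethoxyphenoxy)-1-(1-ethoxyvinyl)-4-oxocyclobut-2-en-1-olate (racemic; not isolated) | [Li+].[O-]C1(C(=C)OCC)C(=O)C=C1Oc1c(OC)cc(Br)cc1OC | intermediate
20 | 3-(4-bromo-2,6-dimethoxyphenoxy)-4-(tert-butyldimethylsilyloxy)-4-(1-ethoxyvinyl)cyclobut-2-en-1-one (racemic) | CCOC(=C)C1(O[Si](C)(C)C(C)(C)C)C(=O)C=C1Oc1c(OC)cc(Br)cc1OC | intermediate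
21 | (3Z)-3-(4-bromo-2,6-dimethoxyphenoxy)-4-(tert-butyldimethylsilyloxy)-5-ethoxyhexa-1,3,5-trien-1-one (dienylketene; not isolated) | O=C=C/C(Oc1c(OC)cc(Br)cc1OC)=C(\C(=C)OCC)O[Si](C)(C)C(C)(C)C | intermediate
22 | 3-(4-bromo-2,6-dimethoxyphenoxy)-4-(tert-butyldimethylsilyloxy)-5-ethoxycyclohexa-2,4-dien-1-one (not isolated) | O=C1C=C(Oc2c(OC)cc(Br)cc2OC)C(O[Si](C)(C)C(C)(C)C)=C(OCC)C1 | intermediate
23 | 3-(4-bromo-2,6-dimethoxyphenoxy)-4-(tert-butyldimethylsilyloxy)-5-ethoxyphenol | CCOc1cc(O)cc(Oc2c(OC)cc(Br)cc2OC)c1O[Si](C)(C)C(C)(C)C | intermediate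
24 | [2-(4-bromo-2,6-dimethoxyphenoxy)-6-ethoxy-4-methoxyphenoxy](tert-butyl)dimethylsilane | CCOc1cc(OC)cc(Oc2c(OC)cc(Br)cc2OC)c1O[Si](C)(C)C(C)(C)C | intermediate
25 | 2-(4-bromo-2,6-dimethoxyphenoxy)-6-ethoxy-4-methoxyphenol | CCOc1cc(OC)cc(Oc2c(OC)cc(Br)cc2OC)c1O | intermediate
26 | 3,5-dimethoxyphenylboronic acid | COc1cc(OC)cc(B(O)O)c1 | starting material
27 | 5-bromo-2-[2-(3,5-dimethoxyphenoxy)-3-ethoxy-5-methoxyphenoxy]-1,3-dimethoxybenzene (ABC bromide) | CCOc1cc(OC)cc(Oc2c(OC)cc(Br)cc2OC)c1Oc1cc(OC)cc(OC)c1 | intermediate
28 | fully etherified pentamer (nine methyl ethers; ethyl ethers on position 2 of rings B and D) | COc1cc(OC)cc(Oc2c(OCC)cc(OC)cc2Oc2c(OC)cc(Oc3c(OCC)cc(OC)cc3Oc3c(OC)cc(OC)cc3OC)cc2OC)c1 | intermediate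
29 | CNP0018313.0, undecahydroxy pentamer (achiral) | Oc1cc(O)cc(Oc2c(O)cc(O)cc2Oc2c(O)cc(Oc3c(O)cc(O)cc3Oc3c(O)cc(O)cc3O)cc2O)c1 | target

**Count and risks**

Total: 17 steps. Longest linear sequence: 11 steps (1–3, then 10–17). The DE branch (steps 4 and 6–9) joins at step 16, and the reagent step 5 feeds steps 6 and 11.

Steps most likely to fail:

1. Step 17. Process: the elevenfold dealkylation may stall at partly alkylated stages (the two ethyl ethers and the ethers beside diaryl ether oxygens last), and the free undecaphenol may be lost to air oxidation and irreversible adsorption during isolation. Fallback (capture and release in place of direct isolation): setting out from 28, the crude product of the BBr3 treatment is not purified but acetylated (Ac2O, pyridine, DMAP, rt) to the undecaacetate F1, which should be stable to air and silica and separable from under-cleaved material (this is returned to BBr3). Acid methanolysis (HCl in MeOH generated from AcCl, rt, Ar) then releases the phenols, and the route is rejoined at 29.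

2. Step 16. Process: C–O bond formation between the hindered phenol and an electron-rich bromide may be sluggish at 100 °C, so that hydrodebromination of the bromide and oxidative decay of the phenol take over. Fallback (room-temperature oxidative coupling in place of the Ullmann reaction): setting out from 27, bromine–lithium exchange (n-BuLi, THF, −78 °C) gives the aryllithium F2, which is quenched with B(OiPr)3 and hydrolysed (1 M HCl) to the ABC boronic acid F3. F3 and 16 are then coupled with Cu(OAc)2, pyridine, 4 Å MS and O2 in CH2Cl2 at rt (Chan–Lam coupling, the boron flanked by two ring hydrogens), and the route is rejoined at 28.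

3. Step 15. Process: ligation and transmetalation at the doubly flanked phenol may be slow, while the para-methoxyphenol is oxidised towards a quinone by divalent copper and oxygen and the boronic acid is consumed by protodeboronation and homocoupling. Fallback (metal-free arylation with a diaryliodonium salt): commercial 1-iodo-3,5-dimethoxybenzene is oxidised with mCPBA and TsOH·H2O in MeCN to the hydroxy(tosyloxy)iodoarene F4 and condensed in the same flask with 1,3,5-trimethoxybenzene to (3,5-dimethoxyphenyl)(2,4,6-trimethoxyphenyl)iodonium tosylate F5. Setting out from 25, deprotonation with t-BuOK in toluene and treatment with F5 at rt to 50 °C should transfer the dimethoxyphenyl group by ligand coupling at trivalent iodine, the trimethoxyphenyl group staying on iodine and the aryl bromide being untouched. The route is rejoined at 27.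

**Further compounds**

F1 | step 17 | undecaacetate of 29 (all eleven phenols acetylated) | CC(=O)Oc1cc(OC(C)=O)cc(Oc2c(OC(C)=O)cc(OC(C)=O)cc2Oc2c(OC(C)=O)cc(Oc3c(OC(C)=O)cc(OC(C)=O)cc3Oc3c(OC(C)=O)cc(OC(C)=O)cc3OC(C)=O)cc2OC(C)=O)c1
F2 | step 16 | {4-[2-(3,5-dimethoxyphenoxy)-3-ethoxy-5-methoxyphenoxy]-3,5-dimethoxyphenyl}lithium (not isolated) | CCOc1cc(OC)cc(Oc2c(OC)cc([Li])cc2OC)c1Oc1cc(OC)cc(OC)c1
F3 | step 16 | {4-[2-(3,5-dimethoxyphenoxy)-3-ethoxy-5-methoxyphenoxy]-3,5-dimethoxyphenyl}boronic acid | CCOc1cc(OC)cc(Oc2c(OC)cc(B(O)O)cc2OC)c1Oc1cc(OC)cc(OC)c1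
F4 | step 15 | 1-[hydroxy(tosyloxy)iodo]-3,5-dimethoxybenzene (not isolated) | COc1cc(OC)cc(I(O)OS(=O)(=O)c2ccc(C)cc2)c1
F5 | step 15 | (3,5-dimethoxyphenyl)(2,4,6-trimethoxyphenyl)iodonium 4-methylbenzenesulfonate | COc1cc(OC)cc([I+]c2c(OC)cc(OC)cc2OC)c1.Cc1ccc(S(=O)(=O)[O-])cc1
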